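**Strategy.** The trans tertiary bromide (C4) and secondary chloride (C3) of the cyclohexane ring are read as a masked 1-methylcyclohexene, which makes the ring bond C2–C3 (CH2–CHCl) an sp3–sp2 bond. It is closed last among the C–C bonds: 9-BBN hydroboration of a 2-substituted 1-alkene, followed in the same flask by intramolecular B-alkyl Suzuki–Miyaura coupling with a Z-bromoalkene. The precursor is an open-chain 1,5-diene hanging from C2 of the finished bromo-oxane. The step creates the cyclohexane methine C1 under control of that quaternary carbon and closes the carbocycle. Chlorohydrin formation and retentive OH-to-Br exchange complete the ring.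

Key step: step 10

Remark: atom labels follow the target name (oxane O1, C2 quaternary, C3 carbinol, C5 CHBr, C6 CMe2; cyclohexane C1 methine, C2 CH2, C3 CHCl, C4 CMeBr). Every step ends with an aqueous work-up, and acid 1 is taken as a purchasable compound.

**Step 1**
Reactants: 1 (methoxymethoxy)acetic acid; 2 (R)-4-benzyloxazolidin-2-one
Product: 4 (4R)-4-benzyl-3-[(methoxymethoxy)acetyl]oxazolidin-2-one, via mixed pivalic anhydride 3 (not isolated)
Conditions: PivCl, Et3N, THF, −20 °C; then 2, LiCl, −20 °C → rt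
Reagents that add atoms: none
Why: Mixed-anhydride N-acylation of the Evans auxiliary, in which the oxazolidinone attacks the less hindered carbonyl of the anhydride; no stereocentre is formed.

**Step 2**
Reactants: 4 (4R)-4-benzyl-3-[(methoxymethoxy)acetyl]oxazolidin-2-one; 5 1-bromo-3-methylbut-2-ene
Product: 7 (4R)-4-benzyl-3-[(2S)-2-(methoxymethoxy)-5-methylhex-4-enoyl]oxazolidin-2-one, via sodium Z-enolate 6 (not isolated)
Conditions: NaN(SiMe3)2, THF, −78 °C; 5, −78 → −45 °C
Reagents that add atoms: none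
Why: Evans glycolate alkylation, in which the chelated Z-enolate is alkylated by the allylic bromide on the face opposite the benzyl group, setting the oxygenated centre as S.

**Step 3**
Reactants: 7 (4R)-4-benzyl-3-[(2S)-2-(methoxymethoxy)-5-methylhex-4-enoyl]oxazolidin-2-one
Product: 8 (2S)-N-methoxy-2-(methoxymethoxy)-N,5-dimethylhex-4-enamide
Conditions: MeNH(OMe)·HCl, AlMe3, CH2Cl2, 0 °C → rt
Reagents that add atoms: N,O-dimethylhydroxylamine hydrochloride, CNOC.Cl
Why: Weinreb transamidation with the aluminium amide cleaves the exocyclic acyl group without touching the α-stereocentre and returns the auxiliary.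

**Step 4**
Reactants: 8 (2S)-N-methoxy-2-(methoxymethoxy)-N,5-dimethylhex-4-enamide
Product: 9 (3S)-3-(methoxymethoxy)-6-methylhept-5-en-2-one
Conditions: MeMgBr, THF, −78 → 0 °C
Reagents that add atoms: methylmagnesium bromide, C[Mg]Br
Why: Weinreb ketone synthesis, in which the chelated tetrahedral adduct stops at mono-addition and the α-alkoxy centre is not enolised at low temperature.

**Step 5**
Reactants: 10 (4-bromobut-1-yn-1-yl)trimethylsilane; 11 propyne
Product: 15 [(5Z)-6-bromo-5-methylhex-5-en-1-yn-1-yl]trimethylsilane, via Grignard reagent 12 (not isolated), via alkylcopper 13 (not isolated), via alkenylcopper 14 (not isolated)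
Conditions: Mg, Et2O; CuBr·SMe2, Et2O/Me2S, −45 °C; 11, −25 °C; NBS, −50 → 0 °C
Reagents that add atoms: N-bromosuccinimide, O=C1CCC(=O)N1Br
Why: Normant carbocupration adds the alkylcopper syn across propyne (carbon to the internal, copper to the terminal carbon), and bromination of the alkenylcopper with retention fixes the Z geometry (chain cis to bromine).

**Step 6**
Reactants: 15 [(5Z)-6-bromo-5-methylhex-5-en-1-yn-1-yl]trimethylsilane
Product: 16 (1Z)-1-bromo-2-methylhex-1-en-5-yne
Conditions: K2CO3 (cat.), MeOH, rt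
Reagents that add atoms: none
Why: Base-catalysed protodesilylation cleaves only the alkynyl C–Si bond; the bromoalkene is inert.

**Step 7**
Reactants: 16 (1Z)-1-bromo-2-methylhex-1-en-5-yne
Product: 18 (1Z)-1-bromo-5-iodo-2-methylhexa-1,5-diene, via iodoalkenylborane 17 (not isolated)
Conditions: 9-iodo-9-BBN, pentane, −20 °C; AcOH, 0 °C
Reagents that add atoms: 9-iodo-9-borabicyclo[3.3.1]nonane, IB1C2CCCC1CCC2
Why: Haloboration adds B–I cis across the terminal alkyne with iodine on the internal carbon, and protonolysis of the C–B bond gives the 2-iodo-1-alkene; the trisubstituted bromoalkene does not react.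

**Step 8**
Reactants: 18 (1Z)-1-bromo-5-iodo-2-methylhexa-1,5-diene; 9 (3S)-3-(methoxymethoxy)-6-methylhept-5-en-2-one
Product: 20 (1Z,6S,7S)-1-bromo-7-(methoxymethoxy)-2,6,10-trimethyl-5-methylideneundeca-1,9-dien-6-ol, via alkenylmagnesium chloride 19 (not isolated)
Conditions: i-PrMgCl·LiCl, THF, 0 °C → rt; then 9, −78 °C
Reagents that add atoms: none
Why: Iodine–magnesium exchange is selective for C–I over the alkenyl bromide, and the Grignard reagent adds to the α-alkoxy ketone under Cram chelate control (Mg bridging C=O and the MOM oxygen, attack anti to the prenyl-bearing group), setting the carbinol centre as S.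

**Step 9**
Reactants: 20 (1Z,6S,7S)-1-bromo-7-(methoxymethoxy)-2,6,10-trimethyl-5-methylideneundeca-1,9-dien-6-ol
Product: 21 (2S,3S,5S)-5-bromo-2-[(5Z)-6-bromo-5-methylhexa-1,5-dien-2-yl]-3-(methoxymethoxy)-2,6,6-trimethyloxane
Conditions: TBCO, MeNO2, 0 °C, dark
Reagents that add atoms: 2,4,4,6-tetrabromocyclohexa-2,5-dien-1-one (TBCO), O=C1C(Br)=CC(Br)(Br)C=C1Br
Why: Bromoetherification, in which the most electron-rich (prenyl) alkene forms the bromonium ion and the tertiary hydroxyl opens it at the tertiary carbon (6-endo, Markovnikov) through a chair with bromine and the dienyl group equatorial and methyl and OMOM axial, which should set the C–Br centre as S.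

**Step 10**
Reactants: 21 (2S,3S,5S)-5-bromo-2-[(5Z)-6-bromo-5-methylhexa-1,5-dien-2-yl]-3-(methoxymethoxy)-2,6,6-trimethyloxane
Product: 23 (2S,3S,5S)-5-bromo-3-(methoxymethoxy)-2,6,6-trimethyl-2-[(1R)-4-methylcyclohex-3-en-1-yl]oxane, via alkylborane 22 (not isolated)
Conditions: 9-BBN, THF, 0 → 40 °C; then Pd(dppf)Cl2 (10 mol %), AsPh3, Cs2CO3, DMF/THF/H2O, 0.005 M, 50 °C
Reagents that add atoms: none
Why: 9-BBN adds boron to the terminal carbon of the 2-substituted 1-alkene, and after base activation the primary alkylborane 22 transmetallates to the alkenylpalladium bromide formed by oxidative addition of zerovalent palladium into the Z C(sp2)–Br bond; reductive elimination then forges the CH2–CH= bond. This is the known hydroboration/intramolecular B-alkyl Suzuki–Miyaura cycloalkene synthesis. The cyclohexene closes as a six-membered ring by reductive elimination from a seven-membered palladacycle, the former bromoalkene becoming the endocyclic double bond. The one new stereocentre, cyclohexene C1, is created in the hydroboration under control of the adjacent quaternary oxane C2: with the C2–O1 bond eclipsing the C=CH2 bond (inside-alkoxy conformer), the borane should attack anti to the larger ring carbon C3 and syn to the axial methyl, giving (1R). The step needs alkene chemoselectivity (9-BBN strongly prefers 1,1-disubstituted over trisubstituted alkenes), C(sp2)–Br over secondary C(sp3)–Br oxidative addition (Pd(dppf) does not insert into the unactivated oxane C–Br bond) and cyclisation over oligomerisation (the Z geometry holds the chain cis to bromine; high dilution).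

**Step 11**
Reactants: 23 (2S,3S,5S)-5-bromo-3-(methoxymethoxy)-2,6,6-trimethyl-2-[(1R)-4-methylcyclohex-3-en-1-yl]oxane
Product: 24 (1S,2S,4R)-4-[(2S,3S,5S)-5-bromo-3-(methoxymethoxy)-2,6,6-trimethyloxan-2-yl]-2-chloro-1-methylcyclohexan-1-ol
Conditions: trichloroisocyanuric acid (0.4 equiv), acetone/H2O 4:1, 0 °C → rt
Reagents that add atoms: trichloroisocyanuric acid, O=C1N(Cl)C(=O)N(Cl)C(=O)N1Cl; water, O
Why: Chlorohydrin formation, in which water opens the chloronium ion at the tertiary carbon in the chair-like trans-diaxial (Fürst–Plattner, Markovnikov) mode with the oxanyl group equatorial, which should place OH cis and Cl trans to that group.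

**Step 12**
Reactants: 24 (1S,2S,4R)-4-[(2S,3S,5S)-5-bromo-3-(methoxymethoxy)-2,6,6-trimethyloxan-2-yl]-2-chloro-1-methylcyclohexan-1-ol
Product: 26 (2S,3S,5S)-5-bromo-2-[(1R,3S,4S)-4-bromo-3-chloro-4-methylcyclohexyl]-2,6,6-trimethyloxan-3-ol, via bromomethyl ether 25 (not isolated)
Conditions: TMSBr (5 equiv), CH2Cl2, −30 → 0 °C; aq NaHCO3
Reagents that add atoms: bromotrimethylsilane, C[Si](C)(C)Br
Why: Tertiary alcohol-to-bromide exchange with neighbouring-group participation, in which ionisation of the axial C–O bond is assisted by the antiperiplanar axial chlorine and bromide returns axially anti to chlorine with overall retention to the more stable diaxial dihalide, while the same reagent cleaves the MOM acetal (hydrolysed on work-up).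

**Compound list**
1 | (methoxymethoxy)acetic acid | COCOCC(=O)O | starting material
2 | (R)-4-benzyloxazolidin-2-one | O=C1N[C@H](Cc2ccccc2)CO1 | starting material
3 | (methoxymethoxy)acetic pivalic anhydride | COCOCC(=O)OC(=O)C(C)(C)C | intermediate
4 | (4R)-4-benzyl-3-[(methoxymethoxy)acetyl]oxazolidin-2-one | O=C1OC[C@@H](Cc2ccccc2)N1C(=O)COCOC | intermediate
5 | 1-bromo-3-methylbut-2-ene | CC(C)=CCBr | starting material
6 | sodium Z-enolate of 4 | [Na+].[O-]/C(=C\OCOC)N1[C@H](Cc2ccccc2)COC1=O | intermediate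
7 | (4R)-4-benzyl-3-[(2S)-2-(methoxymethoxy)-5-methylhex-4-enoyl]oxazolidin-2-one | O=C1OC[C@@H](Cc2ccccc2)N1C(=O)[C@@H](OCOC)CC=C(C)C | intermediate
8 | (2S)-N-methoxy-2-(methoxymethoxy)-N,5-dimethylhex-4-enamide | CON(C)C(=O)[C@@H](OCOC)CC=C(C)C | intermediate
9 | (3S)-3-(methoxymethoxy)-6-methylhept-5-en-2-one | CC(=O)[C@@H](OCOC)CC=C(C)C | intermediate
10 | (4-bromobut-1-yn-1-yl)trimethylsilane | C[Si](C)(C)C#CCCBr | starting material
11 | propyne | CC#C | starting material
12 | [4-(trimethylsilyl)but-3-yn-1-yl]magnesium bromide | C[Si](C)(C)C#CCC[Mg]Br | intermediate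
13 | [4-(trimethylsilyl)but-3-yn-1-yl]copper | C[Si](C)(C)C#CCC[Cu] | intermediate
14 | [(1Z)-2-methyl-6-(trimethylsilyl)hex-1-en-5-yn-1-yl]copper | C[Si](C)(C)C#CCC/C(C)=C\[Cu] | intermediate
15 | [(5Z)-6-bromo-5-methylhex-5-en-1-yn-1-yl]trimethylsilane | C[Si](C)(C)C#CCC/C(C)=C\Br | intermediate
16 | (1Z)-1-bromo-2-methylhex-1-en-5-yne | C#CCC/C(C)=C\Br | intermediate
17 | 9-[(1Z,5Z)-6-bromo-2-iodo-5-methylhexa-1,5-dien-1-yl]-9-borabicyclo[3.3.1]nonane | I/C(CC/C(C)=C\Br)=C\B1C2CCCC1CCC2 | intermediate
18 | (1Z)-1-bromo-5-iodo-2-methylhexa-1,5-diene | C=C(I)CC/C(C)=C\Br | intermediate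
19 | [(5Z)-6-bromo-5-methylhexa-1,5-dien-2-yl]magnesium chloride | C=C([Mg]Cl)CC/C(C)=C\Br | intermediate
20 | (1Z,6S,7S)-1-bromo-7-(methoxymethoxy)-2,6,10-trimethyl-5-methylideneundeca-1,9-dien-6-ol | O[C@@](C)(C(=C)CC/C(C)=C\Br)[C@@H](OCOC)CC=C(C)C | intermediate
21 | (2S,3S,5S)-5-bromo-2-[(5Z)-6-bromo-5-methylhexa-1,5-dien-2-yl]-3-(methoxymethoxy)-2,6,6-trimethyloxane | CC1(C)O[C@@](C)(C(=C)CC/C(C)=C\Br)[C@@H](OCOC)C[C@@H]1Br | intermediate
22 | 9-{(2S,5Z)-6-bromo-2-[(2S,3S,5S)-5-bromo-3-(methoxymethoxy)-2,6,6-trimethyloxan-2-yl]-5-methylhex-5-en-1-yl}-9-borabicyclo[3.3.1]nonane | CC1(C)O[C@@](C)([C@@H](CB2C3CCCC2CCC3)CC/C(C)=C\Br)[C@@H](OCOC)C[C@@H]1Br | intermediate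
23 | (2S,3S,5S)-5-bromo-3-(methoxymethoxy)-2,6,6-trimethyl-2-[(1R)-4-methylcyclohex-3-en-1-yl]oxane | CC1(C)O[C@@](C)([C@@H]2CCC(C)=CC2)[C@@H](OCOC)C[C@@H]1Br | intermediate
24 | (1S,2S,4R)-4-[(2S,3S,5S)-5-bromo-3-(methoxymethoxy)-2,6,6-trimethyloxan-2-yl]-2-chloro-1-methylcyclohexan-1-ol | CC1(C)O[C@@](C)([C@@H]2CC[C@](C)(O)[C@@H](Cl)C2)[C@@H](OCOC)C[C@@H]1Br | intermediate
25 | (2S,3S,5S)-5-bromo-2-[(1R,3S,4S)-4-bromo-3-chloro-4-methylcyclohexyl]-3-(bromomethoxy)-2,6,6-trimethyloxane | CC1(C)O[C@@](C)([C@@H]2CC[C@](C)(Br)[C@@H](Cl)C2)[C@@H](OCBr)C[C@@H]1Br | intermediate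
26 | (2S,3S,5S)-5-bromo-2-[(1R,3S,4S)-4-bromo-3-chloro-4-methylcyclohexyl]-2,6,6-trimethyloxan-3-ol | CC1(C)O[C@@](C)([C@@H]2CC[C@](C)(Br)[C@@H](Cl)C2)[C@@H](O)C[C@@H]1Br | target

**Step count and risks**
Total: 12 steps. Longest linear sequence: 9 steps (steps 1–4, then 8–12); the second branch (steps 5–7) joins at step 8.

Step 10 (key step). What may go wrong: poor facial selectivity in the hydroboration next to the quaternary centre, or slow transmetallation of the β-branched alkylborane so that protodeboronation or oligomerisation competes. The fallback sets out from 20 and returns at 23; it replaces open-chain induction by a temporary Si–O tether. (HMe2Si)2NH silylates the tertiary hydroxyl of 20 to the hydridosilyl ether F1. Pt2[(CH2=CHSiMe2)2O]3 then effects intramolecular 5-endo hydrosilylation of the 1,1-disubstituted alkene to the 1,2-oxasilolane F2, with hydrogen delivered inside the five-membered ring from the face of the smaller (methyl) substituent. Tamao–Fleming oxidation (H2O2, KF, KHCO3) should give the 1,3-diol F3. TBCO bromoetherification as in step 9 should give the oxane alcohol F4, and I2, PPh3 and imidazole the primary iodide F5. Zinc dust with LiCl inserts selectively into the C–I bond to give the alkylzinc iodide F6, and Pd(PPh3)4 closes the same CH2–CH= bond by intramolecular Negishi coupling to 23.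

Step 12. What may go wrong: after ionisation of the tertiary C–O bond, proton loss or bromide capture on the wrong face may compete with retentive substitution, and the acid may open the di-tertiary oxane ether. The fallback sets out from 24 and returns at 26; it separates the three events. POCl3/pyridine dehydration by anti elimination (the chlorinated carbon has no antiperiplanar hydrogen) should give the endocyclic alkene F7 together with the exocyclic alkene F8. Both converge on the same tertiary radical under cobalt-mediated hydrogen-atom-transfer (Mukaiyama-type) hydrobromination with Co(acac)2, t-BuOOH, Et3SiH and TsBr; axial bromine transfer anti to the C–Cl bond should give the MOM ether of the target F9. TMSBr at −30 °C then removes only the acetal (through 25) to give 26.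

Step 9. What may go wrong: the hydroxyl may open the bromonium ion at the secondary carbon (5-exo closure) or approach the other alkene face. The fallback sets out from 20 and returns at 21; it uses thermodynamic instead of kinetic control and is the least precedented of the three. The same bromonium source is allowed to give the 5-exo product, the bromo-oxolane F10 with its tertiary bromide. ZnBr2 in MeNO2 should then equilibrate it: the ring oxygen assists ionisation of the tertiary C–Br bond to a bicyclic oxonium ion, which bromide reopens at the secondary carbon with inversion. This funnels the material to the more stable oxane 21 (tertiary ether, equatorial secondary bromide).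

**Further compounds**
F1 | step 10 | (1Z,6S,7S)-1-bromo-6-[(dimethylsilyl)oxy]-7-(methoxymethoxy)-2,6,10-trimethyl-5-methylideneundeca-1,9-diene | C[SiH](C)O[C@@](C)(C(=C)CC/C(C)=C\Br)[C@@H](OCOC)CC=C(C)C
F2 | step 10 | (4S,5S)-4-[(3Z)-4-bromo-3-methylbut-3-en-1-yl]-5-[(1S)-1-(methoxymethoxy)-4-methylpent-3-en-1-yl]-2,2,5-trimethyl-1,2-oxasilolane | C[Si]1(C)C[C@@H](CC/C(C)=C\Br)[C@](C)(O1)[C@@H](OCOC)CC=C(C)C
F3 | step 10 | (2R,3S,4S)-2-[(3Z)-4-bromo-3-methylbut-3-en-1-yl]-4-(methoxymethoxy)-3,7-dimethyloct-6-ene-1,3-diol | OC[C@@H](CC/C(C)=C\Br)[C@](C)(O)[C@@H](OCOC)CC=C(C)C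
F4 | step 10 | (2R,5Z)-6-bromo-2-[(2S,3S,5S)-5-bromo-3-(methoxymethoxy)-2,6,6-trimethyloxan-2-yl]-5-methylhex-5-en-1-ol | CC1(C)O[C@@](C)([C@@H](CO)CC/C(C)=C\Br)[C@@H](OCOC)C[C@@H]1Br
F5 | step 10 | (2S,3S,5S)-5-bromo-2-[(2S,5Z)-6-bromo-1-iodo-5-methylhex-5-en-2-yl]-3-(methoxymethoxy)-2,6,6-trimethyloxane | CC1(C)O[C@@](C)([C@@H](CI)CC/C(C)=C\Br)[C@@H](OCOC)C[C@@H]1Br
F6 | step 10 | {(2S,5Z)-6-bromo-2-[(2S,3S,5S)-5-bromo-3-(methoxymethoxy)-2,6,6-trimethyloxan-2-yl]-5-methylhex-5-en-1-yl}zinc iodide | CC1(C)O[C@@](C)([C@@H](C[Zn]I)CC/C(C)=C\Br)[C@@H](OCOC)C[C@@H]1Br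
F7 | step 12 | (2S,3S,5S)-5-bromo-2-[(1R,5S)-5-chloro-4-methylcyclohex-3-en-1-yl]-3-(methoxymethoxy)-2,6,6-trimethyloxane | CC1(C)O[C@@](C)([C@@H]2CC=C(C)[C@@H](Cl)C2)[C@@H](OCOC)C[C@@H]1Br
F8 | step 12 | (2S,3S,5S)-5-bromo-2-[(1R,3S)-3-chloro-4-methylidenecyclohexyl]-3-(methoxymethoxy)-2,6,6-trimethyloxane | CC1(C)O[C@@](C)([C@@H]2CCC(=C)[C@@H](Cl)C2)[C@@H](OCOC)C[C@@H]1Br
F9 | step 12 | (2S,3S,5S)-5-bromo-2-[(1R,3S,4S)-4-bromo-3-chloro-4-methylcyclohexyl]-3-(methoxymethoxy)-2,6,6-trimethyloxane | CC1(C)O[C@@](C)([C@@H]2CC[C@](C)(Br)[C@@H](Cl)C2)[C@@H](OCOC)C[C@@H]1Br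
F10 | step 9 | (2S,3S,5R)-5-(2-bromopropan-2-yl)-2-[(5Z)-6-bromo-5-methylhexa-1,5-dien-2-yl]-3-(methoxymethoxy)-2-methyloxolane | CC(C)(Br)[C@H]1C[C@H](OCOC)[C@](C)(C(=C)CC/C(C)=C\Br)O1
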